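**Retrosynthetic overview**

1. Numbering: ring C1 (=CH2), C2, C3, C4=C5 (Me on C5), C6, C7, C8 (side chain), C9 (CO2Me); side chain C1′ (CH2OAc), C2′, C3′, C4′, C5′ (carbinol). The strategy rests on the γ,δ-unsaturated acid formed by the C9 carboxyl and the C8–C1′=C2′ unit on the nine-membered ring C1–C9.
2. Key disconnection C8–C9: Ireland–Claisen ring contraction of a 13-membered lactone that joins the C9 acyl carbon to the C2′ oxygen and holds an (E)-C8=C1′ alkene; this one step gives the ring, C8, C9 and the C1′=C2′ geometry.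
3. The C3′=C4′ alkene is carried through that step as an alkyne, so that C2′ bears only one allyl arm; trans hydrosilylation and protodesilylation then give the (E)-alkene, followed by desilylation and acetylation.
4. The lactone comes from Yamaguchi closure of a seco acid whose C2′ carbinol is set by catalytic asymmetric alkynylation (C2′–C3′) of an (E)-enal made by cross metathesis (C8=C1′).
5. The chain comes from hex-5-en-1-yne by carboalumination and oxirane opening (Me–C5, C3–C4) and nickel-catalysed opening of diketene (C1–C2). Ring order: 13-membered lactone first, nine-membered carbocycle second; there is no other ring.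

Key step: step 12

Remark: (S,S)-ProPhenol is taken to deliver the alkynylzinc to the Si face of the enal in step 9 (C2′ = S); if the first run shows the opposite sense, the (R,R)-ligand is used and nothing else changes.

**Route**

Step 1
Reactants: 1 hex-5-en-1-yne; 2 oxirane
Product: 5 (3E)-4-methylocta-3,7-dien-1-ol, via alkenylalane 3 (not isolated), via lithium alanate 4 (not isolated)
Conditions: Me3Al (2 equiv), Cp2ZrCl2 (0.2 equiv), CH2Cl2, 0 °C → rt; volatiles off; n-BuLi, hexane/THF, 0 °C; 2, 0 °C → rt; 1 M HCl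
Reagents that add atoms: trimethylaluminium, C[Al](C)C
Why: Negishi zirconium-catalysed carboalumination adds Me and Al syn across the terminal alkyne only, and the derived lithium alanate opens oxirane with retention at the alkenyl carbon, which fixes the (E)-C4=C5 alkene.

Step 2
Reactants: 5 (3E)-4-methylocta-3,7-dien-1-ol
Product: 6 (5E)-8-bromo-5-methylocta-1,5-diene
Conditions: CBr4, PPh3, CH2Cl2, 0 °C
Reagents that add atoms: tetrabromomethane, BrC(Br)(Br)Br
Why: Appel bromination of the primary homoallylic alcohol is neutral and should leave both alkenes and the alkene geometry untouched.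

Step 3
Reactants: 6 (5E)-8-bromo-5-methylocta-1,5-diene; 7 diketene
Product: 9 (6E)-7-methyl-3-methylideneundeca-6,10-dienoic acid, via Grignard reagent 8 (not isolated)
Conditions: Mg, THF, rt; then 7, NiCl2 (5 mol %), THF, −20 → 0 °C; 1 M HCl
Reagents that add atoms: none
Why: Nickel-catalysed ring opening of diketene by a Grignard reagent (insertion of zerovalent nickel formed in situ into the vinylic C–O bond, transmetalation, reductive elimination) is a known route to 3-methylidene alkanoic acids and should install C1 with its methylidene group, C9 and the carboxyl in one operation.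

Step 4
Reactants: 9 (6E)-7-methyl-3-methylideneundeca-6,10-dienoic acid
Product: 10 methyl (6E)-7-methyl-3-methylideneundeca-6,10-dienoate
Conditions: Me3SiCHN2, MeOH/toluene, 0 °C
Reagents that add atoms: (trimethylsilyl)diazomethane, C[Si](C)(C)C=[N+]=[N-]
Why: Diazoalkane esterification is neutral and fast, so the β,γ-unsaturated acid should be protected without migration of the 3-methylidene double bond.

Step 5
Reactants: 11 2-methylidenepropane-1,3-diol
Product: 13 2-({[tert-butyl(dimethyl)silyl]oxy}methyl)prop-2-en-1-ol, via sodium monoalkoxide 12 (not isolated)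
Conditions: NaH (1 equiv), THF, 0 °C → rt; t-BuMe2SiCl (1 equiv), rt
Reagents that add atoms: tert-butylchlorodimethylsilane, CC(C)(C)[Si](C)(C)Cl
Why: Monodeprotonation of the symmetrical diol and silylation of the sparingly soluble monosodium salt is the standard way to a mono-silyl ether of a symmetrical diol.

Step 6
Reactants: 13 2-({[tert-butyl(dimethyl)silyl]oxy}methyl)prop-2-en-1-ol
Product: 14 2-({[tert-butyl(dimethyl)silyl]oxy}methyl)prop-2-enal
Conditions: MnO2, CH2Cl2, rt
Reagents that add atoms: none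
Why: MnO2 oxidises allylic alcohols selectively to enals under neutral conditions, which suits the polymerisable 2-substituted acrolein.

Step 7
Reactants: 10 methyl (6E)-7-methyl-3-methylideneundeca-6,10-dienoate; 14 2-({[tert-butyl(dimethyl)silyl]oxy}methyl)prop-2-enal
Product: 15 methyl (6E,10E)-11-({[tert-butyl(dimethyl)silyl]oxy}methyl)-7-methyl-3-methylidene-12-oxododeca-6,10-dienoate
Conditions: second-generation Grubbs catalyst RuCl2(=CHPh)(PCy3)(H2IMes) (5 mol %), 14 (3 equiv), CH2Cl2, 40 °C
Reagents that add atoms: none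
Why: Olefin cross metathesis of a terminal alkene with an excess of a 2-substituted acrolein, which does not homodimerise, is known to give the (E)-trisubstituted enal under thermodynamic control (C7 trans to the formyl carbon C2′), while the 1,1-disubstituted and trisubstituted alkenes of 10 should react far more slowly.

Step 8
Reactants: 16 2-methylbut-3-yn-2-ol
Product: 17 triethyl[(2-methylbut-3-yn-2-yl)oxy]silane
Conditions: Et3SiCl, imidazole, DMAP (cat.), DMF, rt
Reagents that add atoms: chlorotriethylsilane, CC[Si](Cl)(CC)CC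
Why: Standard silylation masks the tertiary hydroxyl, which would otherwise consume the zinc reagent in step 9 and the base in step 12.

Step 9
Reactants: 15 methyl (6E,10E)-11-({[tert-butyl(dimethyl)silyl]oxy}methyl)-7-methyl-3-methylidene-12-oxododeca-6,10-dienoate; 17 triethyl[(2-methylbut-3-yn-2-yl)oxy]silane
Product: 19 methyl (6E,10E,12S)-11-({[tert-butyl(dimethyl)silyl]oxy}methyl)-12-hydroxy-7,15-dimethyl-3-methylidene-15-[(triethylsilyl)oxy]hexadeca-6,10-dien-13-ynoate, via alkynyl(methyl)zinc 18 (not isolated)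
Conditions: 17 (2.8 equiv), Me2Zn (3 equiv), (S,S)-ProPhenol (10 mol %), Ph3PO (20 mol %), toluene, rt; then 15, 4 °C; aq. NH4Cl
Reagents that add atoms: none
Why: The dinuclear zinc–ProPhenol catalysed asymmetric alkynylation is known for α-substituted enals, is 1,2-selective and tolerates esters; the chiral catalyst should deliver the alkynyl group to the Si face of the aldehyde and so set C2′ as S.

Step 10
Reactants: 19 methyl (6E,10E,12S)-11-({[tert-butyl(dimethyl)silyl]oxy}methyl)-12-hydroxy-7,15-dimethyl-3-methylidene-15-[(triethylsilyl)oxy]hexadeca-6,10-dien-13-ynoate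
Product: 21 (6E,10E,12S)-11-({[tert-butyl(dimethyl)silyl]oxy}methyl)-12-hydroxy-7,15-dimethyl-3-methylidene-15-[(triethylsilyl)oxy]hexadeca-6,10-dien-13-ynoic acid, via trimethylstannyl ester 20 (not isolated)
Conditions: Me3SnOH, ClCH2CH2Cl, 70 °C; cold 0.1 M HCl wash
Reagents that add atoms: trimethyltin hydroxide, C[Sn](C)(C)O
Why: Trimethyltin hydroxide cleaves methyl esters by a near-neutral acyl transfer, so the β,γ-unsaturated acid should be released without conjugation of the double bond and with both silyl ethers intact.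

Step 11
Reactants: 21 (6E,10E,12S)-11-({[tert-butyl(dimethyl)silyl]oxy}methyl)-12-hydroxy-7,15-dimethyl-3-methylidene-15-[(triethylsilyl)oxy]hexadeca-6,10-dien-13-ynoic acid
Product: 23 (7E,11E,13S)-12-({[tert-butyl(dimethyl)silyl]oxy}methyl)-8-methyl-4-methylidene-13-{3-methyl-3-[(triethylsilyl)oxy]but-1-yn-1-yl}-1-oxacyclotrideca-7,11-dien-2-one, via mixed anhydride 22 (not isolated)
Conditions: 2,4,6-Cl3C6H2COCl, Et3N, THF, rt; then slow addition to DMAP, toluene (1 mM), 40 °C
Reagents that add atoms: none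
Why: Yamaguchi macrolactonisation acylates the only free hydroxyl (C2′) with the mixed anhydride under high dilution, and the two (E)-alkenes restrict the seco acid so that closure of the unstrained 13-membered ring should compete well with oligomerisation.

Step 12
Reactants: 23 (7E,11E,13S)-12-({[tert-butyl(dimethyl)silyl]oxy}methyl)-8-methyl-4-methylidene-13-{3-methyl-3-[(triethylsilyl)oxy]but-1-yn-1-yl}-1-oxacyclotrideca-7,11-dien-2-one
Product: 27 (1R,2S,5E)-2-[(2Z)-1-{[tert-butyl(dimethyl)silyl]oxy}-6-methyl-6-[(triethylsilyl)oxy]hept-2-en-4-yn-2-yl]-5-methyl-9-methylidenecyclonon-5-ene-1-carboxylic acid, via lithium dienolate 24 (not isolated), via silyl ketene acetal 25 (not isolated), via trimethylsilyl ester 26 (not isolated)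
Conditions: LiN(iPr)2 (1.5 equiv), Me3SiCl/Et3N (1:1), THF/DMPU (4:1), −78 °C → rt, then 45 °C; aq. citric acid
Reagents that add atoms: none
Why: LiN(iPr)2 removes the C9 proton (α to the lactone carbonyl and allylic to C1=CH2), O-silylation gives the (Z)-silyl ketene acetal 25, and its C9=C(OSi)–O–C2′–C1′=C8 array undergoes a concerted suprafacial [3,3] sigmatropic shift to silyl ester 26, which aqueous acid hydrolyses to 27. This is the Ireland–Claisen (ester-enolate Claisen) ring contraction known for macrocyclic allylic lactones, which gives 2-alkenylcycloalkanecarboxylic acids, applied here to a 13-membered lactone. The nine-membered ring C1–C9 closes by transannular C8–C9 bonding as the C2′–O bond of the lactone breaks (13 to 9 ring contraction), so the strain of the (E)-cyclononene is paid for by the new carboxyl C=O bond. C8 is set by 1,3-chirality transfer from the S carbinol carbon C2′ across the (E)-C8=C1′ alkene with the alkynyl group on C2′ pseudo-equatorial, which also places C3′ trans to C8 on the new C1′=C2′ alkene. C9 is set by the chair transition state with the tether ends C1 and C7 both pseudo-equatorial, which gives the trans C8/C9 pair and needs the ketene acetal with C1 syn to OSiMe3 that enolisation in THF–DMPU should favour. The step also needs the shift to run through the allyl arm and not the alkynyl arm on C2′; the alkyne could only bond at C4′, which is shielded by the quaternary C5′ and would give an allene, and allyl participation is the known preference in Claisen rearrangements of alkenyl alkynyl carbinol derivatives.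

Step 13
Reactants: 27 (1R,2S,5E)-2-[(2Z)-1-{[tert-butyl(dimethyl)silyl]oxy}-6-methyl-6-[(triethylsilyl)oxy]hept-2-en-4-yn-2-yl]-5-methyl-9-methylidenecyclonon-5-ene-1-carboxylic acid
Product: 28 methyl (1R,2S,5E)-2-[(2Z)-1-{[tert-butyl(dimethyl)silyl]oxy}-6-methyl-6-[(triethylsilyl)oxy]hept-2-en-4-yn-2-yl]-5-methyl-9-methylidenecyclonon-5-ene-1-carboxylate
Conditions: Me3SiCHN2, MeOH/toluene, 0 °C
Reagents that add atoms: (trimethylsilyl)diazomethane, C[Si](C)(C)C=[N+]=[N-]
Why: Neutral diazoalkane methylation avoids any base at C9, which is epimerisable because it is both α to the carboxyl and allylic.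

Step 14
Reactants: 28 methyl (1R,2S,5E)-2-[(2Z)-1-{[tert-butyl(dimethyl)silyl]oxy}-6-methyl-6-[(triethylsilyl)oxy]hept-2-en-4-yn-2-yl]-5-methyl-9-methylidenecyclonon-5-ene-1-carboxylate
Product: 29 methyl (1R,2S,5E)-2-[(2Z,4Z)-1-{[tert-butyl(dimethyl)silyl]oxy}-6-methyl-4-(triethoxysilyl)-6-[(triethylsilyl)oxy]hepta-2,4-dien-2-yl]-5-methyl-9-methylidenecyclonon-5-ene-1-carboxylate
Conditions: (EtO)3SiH (1.3 equiv), [Cp*Ru(MeCN)3]PF6 (5 mol %), CH2Cl2, 0 °C → rt
Reagents that add atoms: triethoxysilane, CCO[SiH](OCC)OCC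
Why: Hydrosilylation of internal alkynes with the cationic ruthenium catalyst is known to proceed by trans addition and to prefer alkynes over alkenes, also for 1,3-enynes; silicon is expected at C3′, away from the quaternary C5′, and either regioisomer would lead to the same alkene in step 15.

Step 15
Reactants: 29 methyl (1R,2S,5E)-2-[(2Z,4Z)-1-{[tert-butyl(dimethyl)silyl]oxy}-6-methyl-4-(triethoxysilyl)-6-[(triethylsilyl)oxy]hepta-2,4-dien-2-yl]-5-methyl-9-methylidenecyclonon-5-ene-1-carboxylate
Product: 30 methyl (1R,2S,5E)-2-[(2Z,4E)-1,6-dihydroxy-6-methylhepta-2,4-dien-2-yl]-5-methyl-9-methylidenecyclonon-5-ene-1-carboxylate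
Conditions: Bu4NF, CuI (cat.), THF, 0 °C → rt
Reagents that add atoms: none
Why: Fluoride with CuI protodesilylates alkenyl triethoxysilanes with retention, which turns the trans hydrosilylation into a net trans semi-reduction and should give the (E)-C3′=C4′ alkene, while the same reagent cleaves the TBS and TES ethers.

Step 16
Reactants: 30 methyl (1R,2S,5E)-2-[(2Z,4E)-1,6-dihydroxy-6-methylhepta-2,4-dien-2-yl]-5-methyl-9-methylidenecyclonon-5-ene-1-carboxylate
Product: 31 methyl (1R,2S,5E)-2-[(2Z,4E)-1-(acetyloxy)-6-hydroxy-6-methylhepta-2,4-dien-2-yl]-5-methyl-9-methylidenecyclonon-5-ene-1-carboxylate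
Conditions: Ac2O, pyridine, CH2Cl2, 0 °C
Reagents that add atoms: acetic anhydride, CC(=O)OC(C)=O
Why: Acetylation with Ac2O and pyridine takes the primary allylic hydroxyl and should leave the tertiary hydroxyl, which needs forcing conditions, untouched.

**Compound list**

1 | hex-5-en-1-yne | C=CCCC#C | starting material
2 | oxirane | C1CO1 | starting material
3 | dimethyl[(1E)-2-methylhexa-1,5-dien-1-yl]alumane | C[Al](C)/C=C(\C)CCC=C | intermediate
4 | lithium butyl(dimethyl)[(1E)-2-methylhexa-1,5-dien-1-yl]aluminate | [Li+].CCCC[Al-](C)(C)/C=C(\C)CCC=C | intermediate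
5 | (3E)-4-methylocta-3,7-dien-1-ol | OCC/C=C(\C)CCC=C | intermediate
6 | (5E)-8-bromo-5-methylocta-1,5-diene | BrCC/C=C(\C)CCC=C | intermediate
7 | diketene (4-methylideneoxetan-2-one) | C=C1CC(=O)O1 | starting material
8 | [(3E)-4-methylocta-3,7-dien-1-yl]magnesium bromide | Br[Mg]CC/C=C(\C)CCC=C | intermediate
9 | (6E)-7-methyl-3-methylideneundeca-6,10-dienoic acid | OC(=O)CC(=C)CC/C=C(\C)CCC=C | intermediate
10 | methyl (6E)-7-methyl-3-methylideneundeca-6,10-dienoate | COC(=O)CC(=C)CC/C=C(\C)CCC=C | intermediate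
11 | 2-methylidenepropane-1,3-diol | C=C(CO)CO | starting material
12 | sodium 2-(hydroxymethyl)prop-2-en-1-olate | [Na+].[O-]CC(=C)CO | intermediate
13 | 2-({[tert-butyl(dimethyl)silyl]oxy}methyl)prop-2-en-1-ol | C=C(CO)CO[Si](C)(C)C(C)(C)C | intermediate
14 | 2-({[tert-butyl(dimethyl)silyl]oxy}methyl)prop-2-enal | C=C(C=O)CO[Si](C)(C)C(C)(C)C | intermediate
15 | methyl (6E,10E)-11-({[tert-butyl(dimethyl)silyl]oxy}methyl)-7-methyl-3-methylidene-12-oxododeca-6,10-dienoate | COC(=O)CC(=C)CC/C=C(\C)CC/C=C(/C=O)CO[Si](C)(C)C(C)(C)C | intermediate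
16 | 2-methylbut-3-yn-2-ol | CC(C)(O)C#C | starting material
17 | triethyl[(2-methylbut-3-yn-2-yl)oxy]silane | C#CC(C)(C)O[Si](CC)(CC)CC | intermediate
18 | methyl{3-methyl-3-[(triethylsilyl)oxy]but-1-yn-1-yl}zinc | C[Zn]C#CC(C)(C)O[Si](CC)(CC)CC | intermediate
19 | methyl (6E,10E,12S)-11-({[tert-butyl(dimethyl)silyl]oxy}methyl)-12-hydroxy-7,15-dimethyl-3-methylidene-15-[(triethylsilyl)oxy]hexadeca-6,10-dien-13-ynoate | COC(=O)CC(=C)CC/C=C(\C)CC/C=C(CO[Si](C)(C)C(C)(C)C)/[C@@H](O)C#CC(C)(C)O[Si](CC)(CC)CC | intermediate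
20 | trimethylstannyl (6E,10E,12S)-11-({[tert-butyl(dimethyl)silyl]oxy}methyl)-12-hydroxy-7,15-dimethyl-3-methylidene-15-[(triethylsilyl)oxy]hexadeca-6,10-dien-13-ynoate | C[Sn](C)(C)OC(=O)CC(=C)CC/C=C(\C)CC/C=C(CO[Si](C)(C)C(C)(C)C)/[C@@H](O)C#CC(C)(C)O[Si](CC)(CC)CC | intermediate
21 | (6E,10E,12S)-11-({[tert-butyl(dimethyl)silyl]oxy}methyl)-12-hydroxy-7,15-dimethyl-3-methylidene-15-[(triethylsilyl)oxy]hexadeca-6,10-dien-13-ynoic acid | OC(=O)CC(=C)CC/C=C(\C)CC/C=C(CO[Si](C)(C)C(C)(C)C)/[C@@H](O)C#CC(C)(C)O[Si](CC)(CC)CC | intermediate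
22 | mixed anhydride of 21 with 2,4,6-trichlorobenzoic acid | O=C(OC(=O)CC(=C)CC/C=C(\C)CC/C=C(CO[Si](C)(C)C(C)(C)C)/[C@@H](O)C#CC(C)(C)O[Si](CC)(CC)CC)c1c(Cl)cc(Cl)cc1Cl | intermediate
23 | (7E,11E,13S)-12-({[tert-butyl(dimethyl)silyl]oxy}methyl)-8-methyl-4-methylidene-13-{3-methyl-3-[(triethylsilyl)oxy]but-1-yn-1-yl}-1-oxacyclotrideca-7,11-dien-2-one | C=C1CC/C=C(\C)CC/C=C(CO[Si](C)(C)C(C)(C)C)/[C@H](C#CC(C)(C)O[Si](CC)(CC)CC)OC(=O)C1 | intermediate
24 | lithium dienolate of 23 (C9=C(OLi)O, C1 syn to OLi) | C=C1CC/C=C(\C)CC/C=C(CO[Si](C)(C)C(C)(C)C)/[C@H](C#CC(C)(C)O[Si](CC)(CC)CC)O/C([O-])=C/1.[Li+] | intermediate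
25 | (2Z)-trimethylsilyl ketene acetal of 23 (C1 syn to OSiMe3) | C=C1CC/C=C(\C)CC/C=C(CO[Si](C)(C)C(C)(C)C)/[C@H](C#CC(C)(C)O[Si](CC)(CC)CC)O/C(O[Si](C)(C)C)=C/1 | intermediate
26 | trimethylsilyl ester of 27 | C=C1CC/C=C(\C)CC[C@H](/C(=C/C#CC(C)(C)O[Si](CC)(CC)CC)CO[Si](C)(C)C(C)(C)C)[C@H]1C(=O)O[Si](C)(C)C | intermediate
27 | (1R,2S,5E)-2-[(2Z)-1-{[tert-butyl(dimethyl)silyl]oxy}-6-methyl-6-[(triethylsilyl)oxy]hept-2-en-4-yn-2-yl]-5-methyl-9-methylidenecyclonon-5-ene-1-carboxylic acid | C=C1CC/C=C(\C)CC[C@H](/C(=C/C#CC(C)(C)O[Si](CC)(CC)CC)CO[Si](C)(C)C(C)(C)C)[C@H]1C(=O)O | intermediate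
28 | methyl (1R,2S,5E)-2-[(2Z)-1-{[tert-butyl(dimethyl)silyl]oxy}-6-methyl-6-[(triethylsilyl)oxy]hept-2-en-4-yn-2-yl]-5-methyl-9-methylidenecyclonon-5-ene-1-carboxylate | C=C1CC/C=C(\C)CC[C@H](/C(=C/C#CC(C)(C)O[Si](CC)(CC)CC)CO[Si](C)(C)C(C)(C)C)[C@H]1C(=O)OC | intermediate
29 | methyl (1R,2S,5E)-2-[(2Z,4Z)-1-{[tert-butyl(dimethyl)silyl]oxy}-6-methyl-4-(triethoxysilyl)-6-[(triethylsilyl)oxy]hepta-2,4-dien-2-yl]-5-methyl-9-methylidenecyclonon-5-ene-1-carboxylate | C=C1CC/C=C(\C)CC[C@H](/C(=C/C(=C/C(C)(C)O[Si](CC)(CC)CC)[Si](OCC)(OCC)OCC)CO[Si](C)(C)C(C)(C)C)[C@H]1C(=O)OC | intermediate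
30 | methyl (1R,2S,5E)-2-[(2Z,4E)-1,6-dihydroxy-6-methylhepta-2,4-dien-2-yl]-5-methyl-9-methylidenecyclonon-5-ene-1-carboxylate | C=C1CC/C=C(\C)CC[C@H](/C(=C/C=C/C(C)(C)O)CO)[C@H]1C(=O)OC | intermediate
31 | methyl (1R,2S,5E)-2-[(2Z,4E)-1-(acetyloxy)-6-hydroxy-6-methylhepta-2,4-dien-2-yl]-5-methyl-9-methylidenecyclonon-5-ene-1-carboxylate | C=C1CC/C=C(\C)CC[C@H](/C(=C/C=C/C(C)(C)O)COC(C)=O)[C@H]1C(=O)OC | target

**Step count and risks**

Total: 16 steps. Longest linear sequence: 13 steps (steps 1–4, 7, 9–16, from hex-5-en-1-yne).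

Steps most likely to fail:

1. Step 12 (key step). The ketene acetal may form with the opposite geometry, or the shift may pass through a boat, so that C9 is set cis to C8. The shift may also be diverted through the alkynyl arm, or stall against the strain of closing the (E)-cyclononene. Fallback: it sets out from 23 and returns at 28. The rearrangement would be run as in step 12 and the ring-contracted acid accepted whatever its C9 configuration. The C9 epimer, (1S,2S,5E)-2-[(2Z)-1-{[tert-butyl(dimethyl)silyl]oxy}-6-methyl-6-[(triethylsilyl)oxy]hept-2-en-4-yn-2-yl]-5-methyl-9-methylidenecyclonon-5-ene-1-carboxylic acid F1, would be methylated with Me3SiCHN2 to the C9-epimeric methyl ester F2. F2 would then be equilibrated through its ester dienolate (NaOMe, MeOH, rt); α-reprotonation keeps the exocyclic alkene and should settle C9 in the trans arrangement of the two large vicinal groups, which is 28. C9 is then set under thermodynamic control after the ring is made and not by the transition-state geometry.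

2. Step 14. Hydrometalation of the hindered internal alkyne, flanked by a quaternary carbon and a trisubstituted alkene, may be slow or unselective, and the cationic ruthenium catalyst may attack the strained ring alkene. Fallback: it sets out from 28 and returns at 30. Both silyl ethers of 28 would be cleaved first (Bu4NF/AcOH, THF) to the enyne diol methyl (1R,2S,5E)-2-[(2Z)-1,6-dihydroxy-6-methylhept-2-en-4-yn-2-yl]-5-methyl-9-methylidenecyclonon-5-ene-1-carboxylate F3. Its alkyne, now activated by the free α-hydroxyl on C5′, would be reduced to the (E)-alkene by divalent chromium (CrSO4, DMF/H2O, rt), a known trans-selective reduction of α-hydroxy alkynes that leaves esters and isolated alkenes alone. This gives 30 without ruthenium or silicon.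

3. Step 11. The 3-methylidene double bond may migrate into conjugation when the acyl group is activated in the presence of base, and oligomerisation may outrun ring closure. Fallback: it sets out from 15 and returns at 23. The alkynylation of step 9 would be run with (R,R)-ProPhenol to give the 12R carbinol methyl (6E,10E,12R)-11-({[tert-butyl(dimethyl)silyl]oxy}methyl)-12-hydroxy-7,15-dimethyl-3-methylidene-15-[(triethylsilyl)oxy]hexadeca-6,10-dien-13-ynoate F4. Me3SnOH would give the 12R seco acid (6E,10E,12R)-11-({[tert-butyl(dimethyl)silyl]oxy}methyl)-12-hydroxy-7,15-dimethyl-3-methylidene-15-[(triethylsilyl)oxy]hexadeca-6,10-dien-13-ynoic acid F5. A Mitsunobu macrolactonisation (PPh3, diisopropyl azodicarboxylate, toluene, high dilution, 0 °C) would then close the ring by attack of the carboxylate on the activated C2′ carbinol with inversion. This gives 23 without any activation of the acyl group, so the double bond cannot migrate.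

**Further compounds**

F1 | step 12 | (1S,2S,5E)-2-[(2Z)-1-{[tert-butyl(dimethyl)silyl]oxy}-6-methyl-6-[(triethylsilyl)oxy]hept-2-en-4-yn-2-yl]-5-methyl-9-methylidenecyclonon-5-ene-1-carboxylic acid | C=C1CC/C=C(\C)CC[C@H](/C(=C/C#CC(C)(C)O[Si](CC)(CC)CC)CO[Si](C)(C)C(C)(C)C)[C@@H]1C(=O)O
F2 | step 12 | methyl (1S,2S,5E)-2-[(2Z)-1-{[tert-butyl(dimethyl)silyl]oxy}-6-methyl-6-[(triethylsilyl)oxy]hept-2-en-4-yn-2-yl]-5-methyl-9-methylidenecyclonon-5-ene-1-carboxylate | C=C1CC/C=C(\C)CC[C@H](/C(=C/C#CC(C)(C)O[Si](CC)(CC)CC)CO[Si](C)(C)C(C)(C)C)[C@@H]1C(=O)OC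
F3 | step 14 | methyl (1R,2S,5E)-2-[(2Z)-1,6-dihydroxy-6-methylhept-2-en-4-yn-2-yl]-5-methyl-9-methylidenecyclonon-5-ene-1-carboxylate | C=C1CC/C=C(\C)CC[C@H](/C(=C/C#CC(C)(C)O)CO)[C@H]1C(=O)OC
F4 | step 11 | methyl (6E,10E,12R)-11-({[tert-butyl(dimethyl)silyl]oxy}methyl)-12-hydroxy-7,15-dimethyl-3-methylidene-15-[(triethylsilyl)oxy]hexadeca-6,10-dien-13-ynoate | COC(=O)CC(=C)CC/C=C(\C)CC/C=C(CO[Si](C)(C)C(C)(C)C)/[C@H](O)C#CC(C)(C)O[Si](CC)(CC)CC
F5 | step 11 | (6E,10E,12R)-11-({[tert-butyl(dimethyl)silyl]oxy}methyl)-12-hydroxy-7,15-dimethyl-3-methylidene-15-[(triethylsilyl)oxy]hexadeca-6,10-dien-13-ynoic acid | OC(=O)CC(=C)CC/C=C(\C)CC/C=C(CO[Si](C)(C)C(C)(C)C)/[C@H](O)C#CC(C)(C)O[Si](CC)(CC)CC
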